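## Retrosynthetic overview

1. The target is reached from its 6-hydroxy acid by O-benzoylation, and that from the macrocyclic methyl ester by saponification.
2. Key bond C5–C6: a macrocyclising Nozaki–Hiyama–Kishi addition in which the β-carbon of an (E)-β-iodoacrylate acts as a β-acyl vinyl anion (d3, vinylogous homoenolate) towards the aldehyde carbon (a1). Two natively electrophilic carbons are joined; the step closes the 11-membered ring, delivers the γ-oxygenated enoate with the correct alkene geometry and sets C6 under ligand control.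
3. Ring order: the oxirane first (Shi epoxidation of the acyclic (E)-trisubstituted alkene), the carbocycle second.
4. The (E)-β-iodoacrylate comes from an alkylmalonate (iodoform diiodomethylation, then decarboxylative elimination). C10–C11 comes from a B-alkyl Suzuki coupling of hydroborated 2,2-dimethylpent-4-en-1-ol with an (E)-2-iodoalkene, C3–C4 from malonate alkylation, and the alkene geometry from hydrozirconation of pent-3-ynyl tosylate.

Numbering: locants are those of the target name (1S,4E,6R,11S)-6-(benzoyloxy)-7,7,11-trimethyl-12-oxabicyclo[9.1.0]dodec-4-ene-4-carboxylic acid (C1/C11 epoxide carbons, C4 carboxyl-bearing alkene carbon, C6 benzoyloxy carbon, C7 CMe2).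

Assumption: the facial sense of the chromium–sulfonamide complex in step 9 has not been derived for this substrate and is to be established on the first run; the ligand antipode that gives 6R is used (the ligand is N-[2-(4-isopropyl-4,5-dihydro-1,3-oxazol-2-yl)-6-methylphenyl]methanesulfonamide).

Assumption: this ligand and the ent-Shi ketone are treated as purchasable reagents and not counted as steps; 2,2-dimethylpent-4-en-1-ol is bought.

## Route

Step 1
Reactants: 1 pent-3-yn-1-ol
Product: 2 pent-3-yn-1-yl 4-methylbenzenesulfonate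
Conditions: TsCl, Et3N, DMAP (cat.), CH2Cl2, 0 °C to rt
Reagents that add atoms: 4-methylbenzenesulfonyl chloride, Cc1ccc(cc1)S(=O)(=O)Cl
Why: Sulfonylation of the primary alcohol makes the leaving group for the malonate alkylation and removes the free alkoxide that would direct the hydrozirconation to the wrong alkyne carbon.

Step 2
Reactants: 2 pent-3-yn-1-yl 4-methylbenzenesulfonate
Product: 4 (3E)-4-iodopent-3-en-1-yl 4-methylbenzenesulfonate, via alkenylzirconocene chloride 3 (not isolated)
Conditions: Cp2Zr(H)Cl (2 equiv), THF, 50 °C; then I2, 0 °C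
Reagents that add atoms: iodine, II
Why: syn-Hydrozirconation with excess reagent equilibrates to zirconium on the methyl-bearing carbon (about 9:1 or better for methyl alkynes, minor regioisomer removed by chromatography), and iodinolysis with retention gives the (E)-2-iodoalkene that fixes the geometry later carried into the epoxide.

Step 3
Reactants: 4 (3E)-4-iodopent-3-en-1-yl 4-methylbenzenesulfonate; 5 diethyl malonate
Product: 7 diethyl 2-[(3E)-4-iodopent-3-en-1-yl]propanedioate, via sodium diethyl malonate 6 (not isolated)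
Conditions: NaH, 5 (2 equiv), THF/DMF, 0 °C; then 4, NaI (cat.), 60 °C
Reagents that add atoms: none
Why: Malonic ester alkylation (SN2 of the soft enolate on the primary tosylate) installs C4 with both carboxyl carbons while the vinyl iodide is inert.

Step 4
Reactants: 8 2,2-dimethylpent-4-en-1-ol; 7 diethyl 2-[(3E)-4-iodopent-3-en-1-yl]propanedioate
Product: 10 diethyl 2-[(3E)-9-hydroxy-4,8,8-trimethylnon-3-en-1-yl]propanedioate, via bis-borylated alkylborane 9 (not isolated)
Conditions: 9-BBN (2.2 equiv), THF, rt; then 7, Pd(dppf)Cl2 (5 mol%), AsPh3, Cs2CO3, DMF/H2O, rt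
Reagents that add atoms: none
Why: Anti-Markovnikov hydroboration (the hydroxyl is masked in the flask as its borinate) followed by B-alkyl Suzuki–Miyaura coupling, which proceeds with retention at the vinyl iodide and so gives the (E)-trisubstituted alkene stereospecifically.

Step 5
Reactants: 10 diethyl 2-[(3E)-9-hydroxy-4,8,8-trimethylnon-3-en-1-yl]propanedioate
Product: 12 diethyl 2-(diiodomethyl)-2-[(3E)-9-hydroxy-4,8,8-trimethylnon-3-en-1-yl]propanedioate, via sodium malonate enolate 11 (not isolated)
Conditions: NaH (1.1 equiv), Et2O, reflux; then CHI3, reflux, 24 h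
Reagents that add atoms: iodoform, IC(I)I
Why: Diiodomethylation of an alkylmalonate with iodoform (enolate capture of diiodocarbene) makes the quaternary carbon bearing the future C5; with 1.1 equiv of base only the malonate (pKa about 13 against 16–17 for the alcohol) is ionised.

Step 6
Reactants: 12 diethyl 2-(diiodomethyl)-2-[(3E)-9-hydroxy-4,8,8-trimethylnon-3-en-1-yl]propanedioate
Product: 14 methyl (5E)-11-hydroxy-2-[(E)-iodomethylidene]-6,10,10-trimethylundec-5-enoate (iodine cis to the chain CH2, trans to CO2Me), via potassium iodoacrylate salt 13 (not isolated)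
Conditions: KOH, EtOH/H2O 3:1, reflux, 24 h; then CO2 to pH 9, evaporate; MeI, DMF, rt
Reagents that add atoms: potassium hydroxide, [K+].[OH-]; iodomethane, CI
Why: Saponification triggers a decarboxylative anti-elimination of iodide (Grob-type fragmentation, known to give (E)-3-iodo-2-alkylacrylic acids with iodine trans to the carboxyl), and the carboxylate is O-methylated in the same flask.

Step 7
Reactants: 14 methyl (5E)-11-hydroxy-2-[(E)-iodomethylidene]-6,10,10-trimethylundec-5-enoate
Product: 15 methyl (2E)-2-{2-[(2S,3S)-3-(5-hydroxy-4,4-dimethylpentyl)-3-methyloxiran-2-yl]ethyl}-3-iodoprop-2-enoate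
Conditions: ent-Shi ketone (1,2:4,5-di-O-isopropylidene-β-L-erythro-2,3-hexodiulo-2,6-pyranose, 30 mol%), KHSO5 (as Oxone, 2KHSO5·KHSO4·K2SO4), K2CO3, Bu4NHSO4, MeCN/dimethoxymethane/aq. Na2B4O7 buffer, 0 °C
Reagents that add atoms: potassium peroxymonosulfate, [K+].[O-]S(=O)(=O)OO
Why: Shi asymmetric epoxidation (chiral dioxirane, spiro transition state) of the only electron-rich alkene; the D-fructose-derived ketone gives (R,R)-epoxides from (E)-trisubstituted alkenes, so its enantiomer gives the (2S,3S)-oxirane, and the iodoacrylate alkene is too electron-poor to react.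

Step 8
Reactants: 15 methyl (2E)-2-{2-[(2S,3S)-3-(5-hydroxy-4,4-dimethylpentyl)-3-methyloxiran-2-yl]ethyl}-3-iodoprop-2-enoate
Product: 16 methyl (2E)-2-{2-[(2S,3S)-3-(4,4-dimethyl-5-oxopentyl)-3-methyloxiran-2-yl]ethyl}-3-iodoprop-2-enoate
Conditions: Dess–Martin periodinane, NaHCO3, CH2Cl2, 0 °C to rt
Reagents that add atoms: none
Why: Buffered Dess–Martin oxidation turns the neopentyl alcohol into the non-enolisable aldehyde without touching the epoxide, vinyl iodide or ester.

Step 9
Reactants: 16 methyl (2E)-2-{2-[(2S,3S)-3-(4,4-dimethyl-5-oxopentyl)-3-methyloxiran-2-yl]ethyl}-3-iodoprop-2-enoate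
Product: 17 methyl (1S,4E,6R,11S)-6-hydroxy-7,7,11-trimethyl-12-oxabicyclo[9.1.0]dodec-4-ene-4-carboxylate
Conditions: CrCl2 (4 equiv), oxazoline–sulfonamide ligand (4.4 equiv, the antipode that gives 6R), Et3N (4.4 equiv), THF, rt, 1 h; NiCl2 (0.2 equiv); 16 added over 12 h (final 2 mM), rt; aq. ethylenediamine work-up
Reagents that add atoms: none
Why: Nozaki–Hiyama–Kishi macrocyclisation, in which zerovalent nickel inserts into the C–I bond and transmetalation to trivalent chromium gives a β-chromio acrylate (β-acyl vinyl anion, d3) that adds to the aldehyde carbon with retention of alkene geometry at high dilution (helped by the gem-dimethyl group and the ring-cis enoate), the ligand-bound chromium choosing the aldehyde face that gives 6R while the isolated trialkyl epoxide and the ester are inert to CrCl2.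

Step 10
Reactants: 17 methyl (1S,4E,6R,11S)-6-hydroxy-7,7,11-trimethyl-12-oxabicyclo[9.1.0]dodec-4-ene-4-carboxylate
Product: 18 (1S,4E,6R,11S)-6-hydroxy-7,7,11-trimethyl-12-oxabicyclo[9.1.0]dodec-4-ene-4-carboxylic acid
Conditions: LiOH·H2O, THF/MeOH/H2O, rt to 40 °C; NaH2PO4 to pH 4, 0 °C
Reagents that add atoms: lithium hydroxide, [Li+].[OH-]
Why: Ester saponification (BAc2) under conditions that leave the trialkyl epoxide intact; the 6-hydroxyl is trans to the carboxyl across the alkene, so no butenolide can form.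

Step 11
Reactants: 18 (1S,4E,6R,11S)-6-hydroxy-7,7,11-trimethyl-12-oxabicyclo[9.1.0]dodec-4-ene-4-carboxylic acid
Product: 20 (1S,4E,6R,11S)-6-(benzoyloxy)-7,7,11-trimethyl-12-oxabicyclo[9.1.0]dodec-4-ene-4-carboxylic acid (target), via mixed benzoic anhydride 19 (not isolated)
Conditions: BzCl (3 equiv), DMAP (0.2 equiv), pyridine, CH2Cl2, 0 °C to rt; then H2O, THF, rt; pH 4 work-up
Reagents that add atoms: benzoyl chloride, O=C(Cl)c1ccccc1
Why: DMAP-catalysed O-acylation of the hindered allylic alcohol with excess benzoyl chloride also forms the mixed anhydride at the acid, which the aqueous stage hydrolyses at the less hindered benzoyl carbonyl to release the target with all stereocentres untouched.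

## Compound list

1 | pent-3-yn-1-ol | CC#CCCO | starting material
2 | pent-3-yn-1-yl 4-methylbenzenesulfonate | CC#CCCOS(=O)(=O)c1ccc(C)cc1 | intermediate
3 | chlorobis(cyclopentadienyl)[(2E)-5-(tosyloxy)pent-2-en-2-yl]zirconium | C/C(=C\CCOS(=O)(=O)c1ccc(C)cc1)[Zr](Cl)(C1C=CC=C1)C1C=CC=C1 | intermediate (not isolated)
4 | (3E)-4-iodopent-3-en-1-yl 4-methylbenzenesulfonate | C/C(I)=C\CCOS(=O)(=O)c1ccc(C)cc1 | intermediate
5 | diethyl malonate | CCOC(=O)CC(=O)OCC | starting material
6 | sodium diethyl malonate | [Na+].CCOC(=O)[CH-]C(=O)OCC | intermediate (not isolated)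
7 | diethyl 2-[(3E)-4-iodopent-3-en-1-yl]propanedioate | CCOC(=O)C(CC/C=C(\C)I)C(=O)OCC | intermediate
8 | 2,2-dimethylpent-4-en-1-ol | C=CCC(C)(C)CO | starting material
9 | 9-{[5-(9-borabicyclo[3.3.1]nonan-9-yl)-2,2-dimethylpentyl]oxy}-9-borabicyclo[3.3.1]nonane | CC(C)(CCCB1C2CCCC1CCC2)COB1C2CCCC1CCC2 | intermediate (not isolated)
10 | diethyl 2-[(3E)-9-hydroxy-4,8,8-trimethylnon-3-en-1-yl]propanedioate | CCOC(=O)C(CC/C=C(\C)CCCC(C)(C)CO)C(=O)OCC | intermediate
11 | sodium enolate of 10 | [Na+].CCOC(=O)[C-](CC/C=C(\C)CCCC(C)(C)CO)C(=O)OCC | intermediate (not isolated)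
12 | diethyl 2-(diiodomethyl)-2-[(3E)-9-hydroxy-4,8,8-trimethylnon-3-en-1-yl]propanedioate | CCOC(=O)C(CC/C=C(\C)CCCC(C)(C)CO)(C(I)I)C(=O)OCC | intermediate
13 | potassium (5E)-11-hydroxy-2-[(E)-iodomethylidene]-6,10,10-trimethylundec-5-enoate | [K+].[O-]C(=O)/C(CC/C=C(\C)CCCC(C)(C)CO)=C/I | intermediate (not isolated)
14 | methyl (5E)-11-hydroxy-2-[(E)-iodomethylidene]-6,10,10-trimethylundec-5-enoate | COC(=O)/C(CC/C=C(\C)CCCC(C)(C)CO)=C/I | intermediate
15 | methyl (2E)-2-{2-[(2S,3S)-3-(5-hydroxy-4,4-dimethylpentyl)-3-methyloxiran-2-yl]ethyl}-3-iodoprop-2-enoate | OCC(C)(C)CCC[C@]1(C)O[C@H]1CC/C(C(=O)OC)=C\I | intermediate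
16 | methyl (2E)-2-{2-[(2S,3S)-3-(4,4-dimethyl-5-oxopentyl)-3-methyloxiran-2-yl]ethyl}-3-iodoprop-2-enoate | O=CC(C)(C)CCC[C@]1(C)O[C@H]1CC/C(C(=O)OC)=C\I | intermediate
17 | methyl (1S,4E,6R,11S)-6-hydroxy-7,7,11-trimethyl-12-oxabicyclo[9.1.0]dodec-4-ene-4-carboxylate | CC1(C)CCC[C@]2(C)O[C@H]2CC/C(C(=O)OC)=C\[C@H]1O | intermediate
18 | (1S,4E,6R,11S)-6-hydroxy-7,7,11-trimethyl-12-oxabicyclo[9.1.0]dodec-4-ene-4-carboxylic acid | CC1(C)CCC[C@]2(C)O[C@H]2CC/C(C(=O)O)=C\[C@H]1O | intermediate
19 | benzoic (1S,4E,6R,11S)-6-(benzoyloxy)-7,7,11-trimethyl-12-oxabicyclo[9.1.0]dodec-4-ene-4-carboxylic anhydride | CC1(C)CCC[C@]2(C)O[C@H]2CC/C(C(=O)OC(=O)c3ccccc3)=C\[C@H]1OC(=O)c1ccccc1 | intermediate (not isolated)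
20 | (1S,4E,6R,11S)-6-(benzoyloxy)-7,7,11-trimethyl-12-oxabicyclo[9.1.0]dodec-4-ene-4-carboxylic acid | CC1(C)CCC[C@]2(C)O[C@H]2CC/C(C(=O)O)=C\[C@H]1OC(=O)c1ccccc1 | target

## Step count and risks

Total step count: 11. Longest linear sequence: 11 steps (1 to 20); 5 and 8 enter as purchased fragments.

Most likely to fail, first: step 9. The ligand-controlled ring closure may give poor diastereoselectivity, or the epoxide may not survive the chromium salts. The fallback separates ring closure from stereocontrol and installs the epoxide last. It sets out from 14, which is oxidised with Dess–Martin periodinane to methyl (5E)-2-[(E)-iodomethylidene]-6,10,10-trimethyl-11-oxoundec-5-enoate F1. Ligand-free cyclisation (CrCl2, NiCl2 cat., DMSO, 2 mM) gives racemic methyl (1E,8E)-3-hydroxy-4,4,8-trimethylcycloundeca-1,8-diene-1-carboxylate F2. Dess–Martin oxidation gives methyl (1E,8E)-4,4,8-trimethyl-3-oxocycloundeca-1,8-diene-1-carboxylate F3. Corey–Bakshi–Shibata reduction ((S)-Me-CBS, catecholborane, −78 °C, the tertiary-alkyl side acting as the large group) gives methyl (1E,3R,8E)-3-hydroxy-4,4,8-trimethylcycloundeca-1,8-diene-1-carboxylate F4. ent-Shi epoxidation of the electron-rich ring alkene of F4 comes back to the route at 17.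

Second: step 7. The dioxirane may attack the vinyl iodide, or the enantioselectivity on 14 may be poor. The fallback puts the epoxide in before any iodine is present. It sets out from 10, which is epoxidised under the same ent-Shi conditions to diethyl 2-{2-[(2S,3S)-3-(5-hydroxy-4,4-dimethylpentyl)-3-methyloxiran-2-yl]ethyl}propanedioate F5. Diiodomethylation (NaH, CHI3) gives diethyl 2-(diiodomethyl)-2-{2-[(2S,3S)-3-(5-hydroxy-4,4-dimethylpentyl)-3-methyloxiran-2-yl]ethyl}propanedioate F6. KOH in aqueous ethanol gives potassium (2E)-2-{2-[(2S,3S)-3-(5-hydroxy-4,4-dimethylpentyl)-3-methyloxiran-2-yl]ethyl}-3-iodoprop-2-enoate F7, which is methylated in the flask with MeI, so the epoxy acid is never set free, and comes back to the route at 15.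

Third: step 11. Benzoylation of the hindered carbinol next to a free acid may stall or give anhydride-derived by-products. The fallback reverses the last two operations and uses a non-hydrolytic ester cleavage. It sets out from 17, which is benzoylated (BzCl, DMAP, pyridine) to methyl (1S,4E,6R,11S)-6-(benzoyloxy)-7,7,11-trimethyl-12-oxabicyclo[9.1.0]dodec-4-ene-4-carboxylate F8. The methyl ester is then cleaved with Me3SnOH (1,2-dichloroethane, 70 °C), which spares the hindered neopentylic benzoate, and the route is rejoined at 20.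

## Further compounds

F1 | step 9 | methyl (5E)-2-[(E)-iodomethylidene]-6,10,10-trimethyl-11-oxoundec-5-enoate | COC(=O)/C(CC/C=C(\C)CCCC(C)(C)C=O)=C/I
F2 | step 9 | methyl (1E,8E)-3-hydroxy-4,4,8-trimethylcycloundeca-1,8-diene-1-carboxylate (racemic) | CC1(C)CCC/C(C)=C/CC/C(C(=O)OC)=C\C1O
F3 | step 9 | methyl (1E,8E)-4,4,8-trimethyl-3-oxocycloundeca-1,8-diene-1-carboxylate | CC1(C)CCC/C(C)=C/CC/C(C(=O)OC)=C\C1=O
F4 | step 9 | methyl (1E,3R,8E)-3-hydroxy-4,4,8-trimethylcycloundeca-1,8-diene-1-carboxylate | CC1(C)CCC/C(C)=C/CC/C(C(=O)OC)=C\[C@H]1O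
F5 | step 7 | diethyl 2-{2-[(2S,3S)-3-(5-hydroxy-4,4-dimethylpentyl)-3-methyloxiran-2-yl]ethyl}propanedioate | OCC(C)(C)CCC[C@]1(C)O[C@H]1CCC(C(=O)OCC)C(=O)OCC
F6 | step 7 | diethyl 2-(diiodomethyl)-2-{2-[(2S,3S)-3-(5-hydroxy-4,4-dimethylpentyl)-3-methyloxiran-2-yl]ethyl}propanedioate | OCC(C)(C)CCC[C@]1(C)O[C@H]1CCC(C(I)I)(C(=O)OCC)C(=O)OCC
F7 | step 7 | potassium (2E)-2-{2-[(2S,3S)-3-(5-hydroxy-4,4-dimethylpentyl)-3-methyloxiran-2-yl]ethyl}-3-iodoprop-2-enoate | [K+].OCC(C)(C)CCC[C@]1(C)O[C@H]1CC/C(C(=O)[O-])=C\I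
F8 | step 11 | methyl (1S,4E,6R,11S)-6-(benzoyloxy)-7,7,11-trimethyl-12-oxabicyclo[9.1.0]dodec-4-ene-4-carboxylate | CC1(C)CCC[C@]2(C)O[C@H]2CC/C(C(=O)OC)=C\[C@H]1OC(=O)c1ccccc1
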